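Germacrane numbering is used. Everything rests on opening the O–C3 bond of the 3(2H)-furanone (ring O10–C3=C2–C1(=O)–C10) to a ten-membered 10-hydroxy-1-yn-3-one, a carbonyl-transposed, masked 1,3-diketone. In one operation a gold catalyst hydrates C1≡C2 at C1, the C10 hydroxyl adds transannularly to C3 and water leaves. This net isomerisation exploits the C1/C3 dioxygenation of the vinylogous ester and the proximity of O10 to C3 across the carbocycle. The precursor already holds the lactone, both esters and all five stereocentres (C8/C9 from L-tartrate, C10 by chelation, C6/C7 by allylboration). Its ring is closed by a Nozaki–Hiyama–Kishi reaction.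

Key step: step 16

Remark: O6, O8, O9, O10 and O15 are the oxygens on the carbons of the same number. Carbinol 23 is carried on as a mixture of C3 epimers, because C3 becomes trigonal again in step 15.

Step 1
Reactants: 1 dimethyl (4R,5R)-2,2-dimethyl-1,3-dioxolane-4,5-dicarboxylate (dimethyl 2,3-O-isopropylidene-L-tartrate)
Product: 3 methyl (4R,5S)-5-ethynyl-2,2-dimethyl-1,3-dioxolane-4-carboxylate, via aldehyde ester 2 (not isolated)
Conditions: i-Bu2AlH (1.0 equiv), CH2Cl2, −78 °C; then MeOH, K2CO3, dimethyl (1-diazo-2-oxopropyl)phosphonate, −78 °C → rt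
Reagents that add atoms: dimethyl (1-diazo-2-oxopropyl)phosphonate, COP(=O)(OC)C(=[N+]=[N-])C(C)=O
Why: Partial reduction of one of two homotopic esters stops at the aluminium hemiacetal, and Ohira–Bestmann (Seyferth–Gilbert) homologation of the released aldehyde gives the alkyne (C7≡C11); C8 and C9 come unchanged from L-tartaric acid, and the trans-dioxolane is the thermodynamic isomer, so K2CO3 should not erode it.

Step 2
Reactants: 3 methyl (4R,5S)-5-ethynyl-2,2-dimethyl-1,3-dioxolane-4-carboxylate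
Product: 5 1-[(4R,5S)-5-ethynyl-2,2-dimethyl-1,3-dioxolan-4-yl]ethan-1-one, via Weinreb amide 4 (not isolated)
Conditions: MeNH(OMe)·HCl, i-PrMgCl, THF, −20 °C; then MeMgBr, −20 → 0 °C; aq NH4Cl
Reagents that add atoms: N,O-dimethylhydroxylamine hydrochloride (atoms in 4 only), CNOC.Cl; methylmagnesium bromide, C[Mg]Br
Why: This is a one-pot Weinreb ketone synthesis in which the magnesium amide aminolyses the ester and the chelated tetrahedral adduct of MeMgBr prevents over-addition; no stereocentre is touched.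

Step 3
Reactants: 5 1-[(4R,5S)-5-ethynyl-2,2-dimethyl-1,3-dioxolan-4-yl]ethan-1-one; 6 3,3-diethoxyprop-1-yne
Product: 8 (2R)-2-[(4R,5S)-5-ethynyl-2,2-dimethyl-1,3-dioxolan-4-yl]-5,5-diethoxypent-3-yn-2-ol, via alkynylmagnesium bromide 7 (not isolated)
Conditions: 6 (2.5 equiv), EtMgBr, Et2O, 0 °C → rt; then 5, MgBr2·OEt2, CH2Cl2–Et2O, −78 °C
Reagents that add atoms: ethylmagnesium bromide (MgBr in 7 only), CC[Mg]Br
Why: In this Cram-chelate-controlled 1,2-addition of an alkynyl Grignard reagent, magnesium bridges the ketone oxygen and O9, and the nucleophile enters from the side of H9, opposite to C8, which sets C10 (O9/O10 syn).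

Step 4
Reactants: 8 (2R)-2-[(4R,5S)-5-ethynyl-2,2-dimethyl-1,3-dioxolan-4-yl]-5,5-diethoxypent-3-yn-2-ol
Product: 9 ethyl 3-{(4S,5R)-5-[(2R)-5,5-diethoxy-2-hydroxypent-3-yn-2-yl]-2,2-dimethyl-1,3-dioxolan-4-yl}prop-2-ynoate
Conditions: PdCl2 (5 mol %), CuCl2 (2.2 equiv), NaOAc (2.2 equiv), CO (1 atm), EtOH, rt
Reagents that add atoms: carbon monoxide, [C-]#[O+]; ethanol, CCO
Why: Oxidative alkoxycarbonylation (alkynylpalladium, CO insertion, ethanolysis, CuCl2 as terminal oxidant) can only engage the terminal alkyne, and ethanol as solvent keeps exchange at the diethyl acetal degenerate.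

Step 5
Reactants: 9 ethyl 3-{(4S,5R)-5-[(2R)-5,5-diethoxy-2-hydroxypent-3-yn-2-yl]-2,2-dimethyl-1,3-dioxolan-4-yl}prop-2-ynoate
Product: 11 ethyl (Z)-3-{(4S,5R)-5-[(2R)-5,5-diethoxy-2-hydroxypent-3-yn-2-yl]-2,2-dimethyl-1,3-dioxolan-4-yl}-2-[(4,4,5,5-tetramethyl-1,3,2-dioxaborolan-2-yl)methyl]prop-2-enoate, via alkenylalane 10 (not isolated)
Conditions: i-Bu2AlH (2.3 equiv), HMPA, THF, 0 °C; then ICH2Bpin, 0 °C → rt
Reagents that add atoms: 2-(iodomethyl)-4,4,5,5-tetramethyl-1,3,2-dioxaborolane, ICB1OC(C)(C)C(C)(C)O1; diisobutylaluminium hydride (Al in 10 only), CC(C)C[AlH]CC(C)C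
Why: Conjugate syn-hydroalumination of the ynoate puts hydride on C7 and aluminium on C11, and the alkenylalane then attacks boron and undergoes a stereoretentive Matteson-type 1,2-shift with loss of iodide, so that C8 ends trans to CH2B (E-crotyl-type geometry).

Step 6
Reactants: 12 but-2-yne-1,4-diol
Product: 13 4-[(tert-butyldiphenylsilyl)oxy]but-2-yn-1-ol
Conditions: 12 (3 equiv), TBDPSCl (1 equiv), imidazole, DMF, 0 °C → rt
Reagents that add atoms: tert-butyl(chloro)diphenylsilane, CC(C)(C)[Si](Cl)(c1ccccc1)c1ccccc1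
Why: This is a statistical monosilylation of a symmetrical diol used in excess, and the TBDPS group is chosen to outlast the later acid steps.

Step 7
Reactants: 13 4-[(tert-butyldiphenylsilyl)oxy]but-2-yn-1-ol
Product: 15 (Z)-4-[(tert-butyldiphenylsilyl)oxy]-3-iodobut-2-en-1-ol, via cyclic alkenylalanate 14 (not isolated)
Conditions: NaAlH2(OCH2CH2OMe)2, THF, 0 °C → rt; then I2, −78 → 0 °C
Reagents that add atoms: iodine, II; sodium bis(2-methoxyethoxy)aluminium dihydride (atoms in 14 only), [Na+].COCCO[AlH2-]OCCOC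
Why: Hydroxyl-directed trans-hydroalumination delivers hydride to C5 and forms a five-membered alanate whose C4–Al bond is cleaved by iodine with retention, which fixes the geometry in which iodine (later C3) is cis to C6.

Step 8
Reactants: 15 (Z)-4-[(tert-butyldiphenylsilyl)oxy]-3-iodobut-2-en-1-ol
Product: 16 (Z)-4-[(tert-butyldiphenylsilyl)oxy]-3-iodobut-2-enal
Conditions: MnO2, CH2Cl2, rt
Reagents that add atoms: none
Why: Allylic oxidation with MnO2 is neutral and should leave the Z-iodoalkene and the silyl ether intact.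

Step 9
Reactants: 11 allylboronate (C7–C14, C1–C3); 16 (Z)-4-[(tert-butyldiphenylsilyl)oxy]-3-iodobut-2-enal
Product: 18 trans-6,12-lactone acetonide (α-methylene-γ-butyrolactone carrying at C6 the (Z)-2-iodo-3-(TBDPS-oxy)prop-1-enyl group and at C7 the dioxolane of 11; C6–C10 configured as in 28), via borate 17 (not isolated)
Conditions: toluene, 4 Å molecular sieves, 90 °C
Reagents that add atoms: none
Why: Thermal allylboration through a closed chair transition state is followed by lactonisation, so the E-crotyl-type boronate gives the anti adduct and hence the trans-lactone (C6/C7); A(1,3) strain with the cis ester holds H8 in the alkene plane, so the aldehyde should add to the C7 face anti to the bulky C9 branch and past the tied-back O8.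

Step 10
Reactants: 18 trans-6,12-lactone acetonide
Product: 19 8,9,10-triol lactone (acetal, vinyl iodide and TBDPS ether retained)
Conditions: camphorsulfonic acid (0.2 equiv), EtOH, 40 °C
Reagents that add atoms: none
Why: Acid-catalysed transketalisation to ethanol removes the isopropylidene group while exchange at the C3 acetal is degenerate; the TBDPS ether is acid-stable, and the trans-6,12-lactone is favoured over a cis-8,12-lactone.

Step 11
Reactants: 19 8,9,10-triol lactone
Product: 20 8-O-methacrylate (9,10-diol)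
Conditions: methacrylic anhydride (1.05 equiv), Et3N, DMAP (5 mol %), CH2Cl2, −30 °C
Reagents that add atoms: methacrylic anhydride, C=C(C)C(=O)OC(=O)C(C)=C
Why: In this kinetically controlled DMAP-catalysed acylation, O8 is the only hydroxyl that is neither tertiary (O10) nor neopentyl-like beside quaternary C10 (O9).

Step 12
Reactants: 20 8-O-methacrylate (9,10-diol)
Product: 21 8-O-methacrylate 9-O-senecioate (free tertiary 10-OH, C3 diethyl acetal)
Conditions: 3-methylbut-2-enoic acid, 2,4,6-trichlorobenzoyl chloride, Et3N, THF, rt; then 20, DMAP, toluene, rt → 40 °C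
Reagents that add atoms: 3-methylbut-2-enoic acid, CC(C)=CC(=O)O
Why: Yamaguchi esterification forces the hindered O9 to react, avoids the ketene pathway that deconjugates senecioyl chloride, and leaves the tertiary O10–H free.

Step 13
Reactants: 21 8-O-methacrylate 9-O-senecioate acetal
Product: 22 ynal (C3 aldehyde on C1≡C2; vinyl iodide at C4)
Conditions: p-TsOH·H2O (10 mol %), acetone–H2O (10:1), 40 °C
Reagents that add atoms: water, O
Why: Acid-catalysed acetal hydrolysis unmasks the aldehyde, and the electron-poor alkyne disfavours ionisation of the tertiary propargylic alcohol.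

Step 14
Reactants: 22 ynal
Product: 23 ten-membered 3,10-dihydroxy-4-en-1-yne (germacranolide carbocycle, C3 epimers)
Conditions: CrCl2 (8 equiv), NiCl2 (2 mol %), DMSO–THF, slow addition to 2 mM, rt
Reagents that add atoms: none
Why: In this intramolecular Nozaki–Hiyama–Kishi reaction, nickel-catalysed formation of the alkenylchromium species proceeds with retention of geometry, and its chemoselective 1,2-addition to the aldehyde under high dilution closes the C3–C4 bond; the new C3 centre is uncontrolled and is erased in step 15.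

Step 15
Reactants: 23 ten-membered 3,10-dihydroxy-4-en-1-yne
Product: 24 ten-membered 10-hydroxy-4-en-1-yn-3-one
Conditions: MnO2, CH2Cl2, rt
Reagents that add atoms: none
Why: MnO2 oxidises only the doubly activated (allylic and propargylic) secondary alcohol, and the tertiary 10-OH cannot react.

Step 16
Reactants: 24 ten-membered 10-hydroxy-4-en-1-yn-3-one
Product: 27 15-O-TBDPS ether of the target, via 1,3-diketone 25 (not isolated), via hemiketal 26 (not isolated)
Conditions: Ph3PAuNTf2 (5 mol %), H2O (3 equiv), 1,4-dioxane, 40 °C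
Reagents that add atoms: water, O
Why: The cationic monovalent gold centre binds C1≡C2 of 24, the C3 ketone polarises this alkyne so that water attacks C1 (the β-carbon) in anti fashion, and protodeauration and tautomerisation give the 1,3-diketone 25. The C10 hydroxyl then adds across the ring to the C3 carbonyl (hemiketal 26), and loss of the former ketone oxygen as water creates C2=C3, so that the whole event is an isomerisation with 1,3-carbonyl transposition. The closest known reaction type is the hydrative cyclisation of 4-hydroxyalk-2-ynones to 3(2H)-furanones, that is alkynone hydration followed by cyclodehydration of an α'-hydroxy-1,3-diketone, here run transannularly. The only ring closed is the furanone (O10, C3, C2, C1, C10), by O10–C3 bond formation in a 5-exo-trig mode. No stereocentre is made: C10 keeps its configuration because its C–O bond is never broken, and the hemiketal carbon C3 becomes trigonal again. The step needs activation of the alkyne beside four C=C bonds, hydration at C1 and not C2, and closure by O10 alone, which are secured by the alkynophilic soft π-acid, by the ynone polarisation, and by the acyl groups on O8 and O9 together with the release of alkyne bending strain.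

Step 17
Reactants: 27 15-O-TBDPS ether of the target
Product: 28 target CNP0239488.2
Conditions: HF·pyridine, pyridine–THF, 0 °C → rt
Reagents that add atoms: none
Why: Fluoride-mediated silyl ether cleavage under buffered, non-basic conditions should spare the α-methylene lactone, the furanone and both unsaturated esters.

Compound list
1 | dimethyl (4R,5R)-2,2-dimethyl-1,3-dioxolane-4,5-dicarboxylate | COC(=O)[C@@H]1OC(C)(C)O[C@H]1C(=O)OC | starting material
2 | methyl (4R,5R)-5-formyl-2,2-dimethyl-1,3-dioxolane-4-carboxylate | COC(=O)[C@@H]1OC(C)(C)O[C@H]1C=O | intermediate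
3 | methyl (4R,5S)-5-ethynyl-2,2-dimethyl-1,3-dioxolane-4-carboxylate | COC(=O)[C@@H]1OC(C)(C)O[C@H]1C#C | intermediate
4 | (4R,5S)-5-ethynyl-N-methoxy-N,2,2-trimethyl-1,3-dioxolane-4-carboxamide | CON(C)C(=O)[C@@H]1OC(C)(C)O[C@H]1C#C | intermediate
5 | 1-[(4R,5S)-5-ethynyl-2,2-dimethyl-1,3-dioxolan-4-yl]ethan-1-one | CC(=O)[C@@H]1OC(C)(C)O[C@H]1C#C | intermediate
6 | 3,3-diethoxyprop-1-yne | C#CC(OCC)OCC | starting material
7 | (3,3-diethoxyprop-1-yn-1-yl)magnesium bromide | CCOC(OCC)C#C[Mg]Br | intermediate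
8 | (2R)-2-[(4R,5S)-5-ethynyl-2,2-dimethyl-1,3-dioxolan-4-yl]-5,5-diethoxypent-3-yn-2-ol | CCOC(OCC)C#C[C@@](C)(O)[C@@H]1OC(C)(C)O[C@H]1C#C | intermediate
9 | ethyl 3-{(4S,5R)-5-[(2R)-5,5-diethoxy-2-hydroxypent-3-yn-2-yl]-2,2-dimethyl-1,3-dioxolan-4-yl}prop-2-ynoate | CCOC(OCC)C#C[C@@](C)(O)[C@@H]1OC(C)(C)O[C@H]1C#CC(=O)OCC | intermediate
10 | C11-diisobutylalumino enoate, O10 diisobutylaluminium alkoxide (C8 trans to Al) | CCOC(OCC)C#C[C@@](C)(O[Al](CC(C)C)CC(C)C)[C@@H]1OC(C)(C)O[C@H]1/C=C(/[Al](CC(C)C)CC(C)C)C(=O)OCC | intermediate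
11 | ethyl (Z)-3-{(4S,5R)-5-[(2R)-5,5-diethoxy-2-hydroxypent-3-yn-2-yl]-2,2-dimethyl-1,3-dioxolan-4-yl}-2-[(pinacolboryl)methyl]prop-2-enoate | CCOC(OCC)C#C[C@@](C)(O)[C@@H]1OC(C)(C)O[C@H]1/C=C(/CB1OC(C)(C)C(C)(C)O1)C(=O)OCC | intermediate
12 | but-2-yne-1,4-diol | OCC#CCO | starting material
13 | 4-[(tert-butyldiphenylsilyl)oxy]but-2-yn-1-ol | OCC#CCO[Si](c1ccccc1)(c1ccccc1)C(C)(C)C | intermediate
14 | sodium 2,2-bis(2-methoxyethoxy)-1,2-oxaaluminacyclopent-3-ene alanate (Al on C4, O6 bound) | [Na+].COCCO[Al-]1(OCCOC)OCC=C1CO[Si](c1ccccc1)(c1ccccc1)C(C)(C)C | intermediate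
15 | (Z)-4-[(tert-butyldiphenylsilyl)oxy]-3-iodobut-2-en-1-ol | OC/C=C(\I)CO[Si](c1ccccc1)(c1ccccc1)C(C)(C)C | intermediate
16 | (Z)-4-[(tert-butyldiphenylsilyl)oxy]-3-iodobut-2-enal | O=C/C=C(\I)CO[Si](c1ccccc1)(c1ccccc1)C(C)(C)C | intermediate
17 | anti allylboration adduct, O6 pinacol borate, ethyl ester still open | CCOC(OCC)C#C[C@@](C)(O)[C@@H]1OC(C)(C)O[C@H]1[C@@H](C(=C)C(=O)OCC)[C@H](OB1OC(C)(C)C(C)(C)O1)/C=C(\I)CO[Si](c1ccccc1)(c1ccccc1)C(C)(C)C | intermediate
18 | trans-6,12-lactone, 8,9-acetonide, 10-OH, C3 diethyl acetal, C4 iodide | CCOC(OCC)C#C[C@@](C)(O)[C@@H]1OC(C)(C)O[C@H]1[C@H]2C(=C)C(=O)O[C@@H]2/C=C(\I)CO[Si](c1ccccc1)(c1ccccc1)C(C)(C)C | intermediate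
19 | 8,9,10-triol lactone | CCOC(OCC)C#C[C@@](C)(O)[C@H](O)[C@@H](O)[C@H]1C(=C)C(=O)O[C@@H]1/C=C(\I)CO[Si](c1ccccc1)(c1ccccc1)C(C)(C)C | intermediate
20 | 8-O-methacrylate, 9,10-diol | CCOC(OCC)C#C[C@@](C)(O)[C@H](O)[C@@H](OC(=O)C(C)=C)[C@H]1C(=C)C(=O)O[C@@H]1/C=C(\I)CO[Si](c1ccccc1)(c1ccccc1)C(C)(C)C | intermediate
21 | 8-O-methacrylate 9-O-senecioate, 10-OH, acetal | CCOC(OCC)C#C[C@@](C)(O)[C@H](OC(=O)C=C(C)C)[C@@H](OC(=O)C(C)=C)[C@H]1C(=C)C(=O)O[C@@H]1/C=C(\I)CO[Si](c1ccccc1)(c1ccccc1)C(C)(C)C | intermediate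
22 | seco ynal (C3 aldehyde, C4 iodide) | O=CC#C[C@@](C)(O)[C@H](OC(=O)C=C(C)C)[C@@H](OC(=O)C(C)=C)[C@H]1C(=C)C(=O)O[C@@H]1/C=C(\I)CO[Si](c1ccccc1)(c1ccccc1)C(C)(C)C | intermediate
23 | ten-membered 3,10-dihydroxy-4(Z-ring)-en-1-yne 6,12-olide, C3 epimers | C=C(C)C(=O)O[C@H]1[C@H]2C(=C)C(=O)O[C@@H]2/C=C(/CO[Si](c2ccccc2)(c2ccccc2)C(C)(C)C)C(O)C#C[C@@](C)(O)[C@@H]1OC(=O)C=C(C)C | intermediate
24 | ten-membered 10-hydroxy-4-en-1-yn-3-one 6,12-olide | C=C(C)C(=O)O[C@H]1[C@H]2C(=C)C(=O)O[C@@H]2/C=C(/CO[Si](c2ccccc2)(c2ccccc2)C(C)(C)C)C(=O)C#C[C@@](C)(O)[C@@H]1OC(=O)C=C(C)C | intermediate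
25 | ten-membered 10-hydroxy-1,3-dione | C=C(C)C(=O)O[C@H]1[C@H]2C(=C)C(=O)O[C@@H]2/C=C(/CO[Si](c2ccccc2)(c2ccccc2)C(C)(C)C)C(=O)CC(=O)[C@@](C)(O)[C@@H]1OC(=O)C=C(C)C | intermediate
26 | 3-hydroxy-3,10-epoxy-1-one (transannular hemiketal) | C=C(C)C(=O)O[C@H]1[C@H]2C(=C)C(=O)O[C@@H]2/C=C(/CO[Si](c2ccccc2)(c2ccccc2)C(C)(C)C)C2(O)CC(=O)[C@@](C)(O2)[C@@H]1OC(=O)C=C(C)C | intermediate
27 | 15-O-TBDPS ether of the target | C=C(C)C(=O)O[C@H]1[C@H]2C(=C)C(=O)O[C@@H]2/C=C(/CO[Si](c2ccccc2)(c2ccccc2)C(C)(C)C)C2=CC(=O)[C@@](C)(O2)[C@@H]1OC(=O)C=C(C)C | intermediate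
28 | CNP0239488.2, (6R,7S,8S,9R,10S)-15-hydroxy-8-methacryloyloxy-9-senecioyloxy-1-oxo-3,10-epoxygermacra-2,4(Z),11(13)-trien-6,12-olide | C=C(C)C(=O)O[C@H]1[C@H]2C(=C)C(=O)O[C@@H]2/C=C(/CO)C2=CC(=O)[C@@](C)(O2)[C@@H]1OC(=O)C=C(C)C | target

Total step count: 17. Longest linear sequence: 14 (steps 1–5 and 9–17).

Steps most likely to fail

Step 14. Oligomerisation, and conjugate reduction of the ynal by divalent chromium, may outrun ring closure, because the linear C10–C1≡C2–C3 unit has to bend in the ten-membered transition state. The fallback sets out from 22 and removes both problems with a temporary metal complex. Co2(CO)8 in CH2Cl2 should give the hexacarbonyldicobalt complex of the ynal F1, in which the alkyne carbons are bent and no longer conjugated with the aldehyde. Closure of F1 (CrCl2, NiCl2, high dilution) should give the complexed macrocyclic carbinol F2. Oxidative decomplexation with (NH4)2Ce(NO3)6 in acetone at low temperature comes back to the route at 23.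

Step 9. The hindered, electron-poor boronate may add sluggishly, and the facial bias exerted by C8 (carbon branch anti against oxygen anti) may be weak or may point the wrong way. The fallback hands the choice of face from the substrate to a catalyst. It sets out from 11 and 16 and runs the allylboration under a chiral Brønsted acid, 3,3'-bis(2,4,6-triisopropylphenyl)-1,1'-binaphthyl-2,2'-diyl hydrogen phosphate, in toluene at low temperature. The enantiomer needed is the one that directs the boronate to the Si face of 16, expected to be (S). The chair-controlled anti relationship then fixes C7 together with C6. Warming closes the lactone, and the route is rejoined at 18. No new compound is made (F0).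

Step 16. Participation of the C9 ester carbonyl, binding of the catalyst to the many Lewis-basic sites, or slow hydration of the hindered alkyne may divert or stall the electrophilic activation. The fallback switches to nucleophilic activation and sets out from 24.
- Excess Et2NH in EtOH should add to C1 of the ynone and, reversibly, to C13 of the α-methylene lactone, giving the bis(diethylamine) adduct F3.
- Aqueous AcOH–THF hydrolyses the enaminone to the diketone, which closes to the 13-diethylamino furanone F4.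
- MeI gives the methiodide F5, and NaHCO3 induces Hofmann-type elimination, which restores the methylene group and rejoins the route at 27.

Further compounds
F1 | step 14 | hexacarbonyldicobalt complex of ynal 22 | O=CC#C[C@@](C)(O)[C@H](OC(=O)C=C(C)C)[C@@H](OC(=O)C(C)=C)[C@H]1C(=C)C(=O)O[C@@H]1/C=C(\I)CO[Si](c1ccccc1)(c1ccccc1)C(C)(C)C.[Co].[Co].[C-]#[O+].[C-]#[O+].[C-]#[O+].[C-]#[O+].[C-]#[O+].[C-]#[O+]
F2 | step 14 | hexacarbonyldicobalt complex of carbinol 23 | C=C(C)C(=O)O[C@H]1[C@H]2C(=C)C(=O)O[C@@H]2/C=C(/CO[Si](c2ccccc2)(c2ccccc2)C(C)(C)C)C(O)C#C[C@@](C)(O)[C@@H]1OC(=O)C=C(C)C.[Co].[Co].[C-]#[O+].[C-]#[O+].[C-]#[O+].[C-]#[O+].[C-]#[O+].[C-]#[O+]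
F0 | step 9 | none | none
F3 | step 16 | 1-diethylamino-1-en-3-one (enaminone) with 13-diethylamino-11,13-dihydro lactone | C=C(C)C(=O)O[C@H]1[C@H]2C(CN(CC)CC)C(=O)O[C@@H]2/C=C(/CO[Si](c2ccccc2)(c2ccccc2)C(C)(C)C)C(=O)C=C(N(CC)CC)[C@@](C)(O)[C@@H]1OC(=O)C=C(C)C
F4 | step 16 | 13-diethylamino-11,13-dihydro derivative of 27 | C=C(C)C(=O)O[C@H]1[C@H]2C(CN(CC)CC)C(=O)O[C@@H]2/C=C(/CO[Si](c2ccccc2)(c2ccccc2)C(C)(C)C)C2=CC(=O)[C@@](C)(O2)[C@@H]1OC(=O)C=C(C)C
F5 | step 16 | methiodide of F4 | C=C(C)C(=O)O[C@H]1[C@H]2C(C[N+](C)(CC)CC)C(=O)O[C@@H]2/C=C(/CO[Si](c2ccccc2)(c2ccccc2)C(C)(C)C)C2=CC(=O)[C@@](C)(O2)[C@@H]1OC(=O)C=C(C)C.[I-]
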